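The C40 diester is cut at the two sp2–sp2 single bonds C10–C11 and C10'–C11'. These bonds flank the all-E C11–C11' pentaene, whose carbon frame is twofold symmetric although ring A (the β ring, C1–C6) and ring B (the ε ring, C1'–C6') differ. One pot joins a pentaene linchpin, tributyltin on C11 and pinacol boronate on C11', first to the ring A C10 dienyl iodide by Stille coupling and then, after base is added, to the ring B C10' dienyl iodide by Suzuki–Miyaura coupling. Both iodides already carry their linolenate esters and the stereocentres C3, C3' and C6', so the coupling product is the target.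

Key step: step 17

Remarks and assumptions
- Carotenoid numbering is used throughout; ring A is the β end group, ring B the ε end group.
- Structure check: the three coupling partners (C14 + C12 + C14) add up to the all-E (3R,3'R,6'R) diester; no structural correction is needed.
- Assumption: (R)-α-ionone, the natural enantiomer, is bought in high enantiomeric purity, so C6' is purchased and not resolved.
- Assumption: the (S,S)-ligand in step 4 gives the 4S alcohol (alkenyl side in the place of aryl in the usual model); the sign of rotation is checked on the first run and the (R,R)-complex is used if the sense is opposite.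
- All polyenes are handled under argon in dim light.

Step 1
Reactants: 1 (2E,4E,6E)-2,7-dimethylocta-2,4,6-trienedial; 2 2-(dichloromethyl)-4,4,5,5-tetramethyl-1,3,2-dioxaborolane
Product: 4 (2E,4E,6E,8E)-2,7-dimethyl-9-(4,4,5,5-tetramethyl-1,3,2-dioxaborolan-2-yl)nona-2,4,6,8-tetraenal, via diiodomethyl boronate 3 (not isolated)
Conditions: 2 (0.9 equiv, slow addition), CrCl2 (6 equiv), LiI (3 equiv), THF, 0 °C → rt, dark; unreacted 1 recovered
Reagents that add atoms: none
Why: Takai-type boryl olefination, in which divalent chromium turns the gem-dihalide into a geminal dichromium species that adds to one formyl group and eliminates to the E-alkenylboronate, and mono-olefination should dominate because 2 is limiting and the formyl group left in 4 ends a longer tetraene that no longer feels a second acceptor.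

Step 2
Reactants: 5 dibromomethane; 6 tributyltin chloride
Product: 8 tributyl(dibromomethyl)stannane, via dibromomethyllithium 7 (not isolated)
Conditions: LiN(i-Pr)2, THF/Et2O, −95 °C; then 6, −95 °C → rt
Reagents that add atoms: none
Why: Deprotonation of dibromomethane gives the lithium carbenoid 7, which is stable only at this temperature and displaces chloride at tin (stannylation of a lithium carbenoid).

Step 3
Reactants: 4 boryl tetraenal; 8 tributyl(dibromomethyl)stannane
Product: 10 tributyl[(1E,3E,5E,7E,9E)-3,8-dimethyl-10-(4,4,5,5-tetramethyl-1,3,2-dioxaborolan-2-yl)deca-1,3,5,7,9-pentaen-1-yl]stannane, via diiodomethyl stannane 9 (not isolated)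
Conditions: 8 (2 equiv), CrCl2 (8 equiv), LiI (4 equiv), THF/DMF, rt, dark; chromatography on Et3N-deactivated silica
Reagents that add atoms: none
Why: Stannyl variant of the Takai olefination, E-selective through the same geminal dichromium addition–elimination, with the pinacol boronate inert to divalent chromium and the acid-sensitive carbon–tin bond made last.

Step 4
Reactants: 11 ketoisophorone (2,6,6-trimethylcyclohex-2-ene-1,4-dione)
Product: 12 (4S)-4-hydroxy-2,6,6-trimethylcyclohex-2-en-1-one
Conditions: RuCl[(S,S)-TsDPEN](p-cymene) (1 mol %), KOt-Bu (2 mol %), i-PrOH, rt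
Reagents that add atoms: none
Why: Noyori asymmetric transfer hydrogenation should reduce only the unhindered C4 carbonyl (C1 is screened by the C2 methyl and the C6 gem-dimethyl group), and the chiral ruthenium hydride sets the 4S centre, which becomes C3 of ring A.

Step 5
Reactants: 12 (4S)-4-hydroxy-2,6,6-trimethylcyclohex-2-en-1-one
Product: 13 (4S)-4-{[tert-butyl(dimethyl)silyl]oxy}-2,6,6-trimethylcyclohex-2-en-1-one
Conditions: TBSCl, imidazole, DMF, rt
Reagents that add atoms: tert-butyldimethylsilyl chloride, CC(C)(C)[Si](C)(C)Cl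
Why: Standard silylation of a secondary alcohol masks the hydroxyl against the hydride and amide bases of steps 6 and 8.

Step 6
Reactants: 13 silyl ether of the enone
Product: 15 (4R)-4-{[tert-butyl(dimethyl)silyl]oxy}-2,6,6-trimethylcyclohex-1-en-1-yl trifluoromethanesulfonate, via lithium enolate 14 (not isolated)
Conditions: LiBH(s-Bu)3 (1.05 equiv), THF, −78 °C; then PhNTf2, −78 °C → rt
Reagents that add atoms: N-phenylbis(trifluoromethanesulfonimide), O=S(=O)(N(c1ccccc1)S(=O)(=O)C(F)(F)F)C(F)(F)F
Why: Conjugate hydride addition of the bulky borohydride to the β-unsubstituted, carbonyl-hindered cyclohexenone gives the tetrasubstituted enolate 14 regiospecifically, and O-triflation fixes the C5=C6 double bond of ring A (reductive enol triflate formation).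

Step 7
Reactants: 15 ring A enol triflate; 16 methyl vinyl ketone (but-3-en-2-one)
Product: 17 (3E)-4-[(4R)-4-{[tert-butyl(dimethyl)silyl]oxy}-2,6,6-trimethylcyclohex-1-en-1-yl]but-3-en-2-one
Conditions: Pd(OAc)2 (5 mol %), PPh3 (10 mol %), Et3N, 16 (3 equiv), DMF, 70 °C
Reagents that add atoms: none
Why: Mizoroki–Heck reaction, in which the alkenyl triflate adds oxidatively to zerovalent palladium, methyl vinyl ketone inserts at its unsubstituted carbon and β-hydride elimination gives the E-dienone.

Step 8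
Reactants: 17 silylated 3-hydroxy-β-ionone
Product: 21 tert-butyl({(1R)-4-[(1E)-but-1-en-3-yn-1-yl]-3,5,5-trimethylcyclohex-3-en-1-yl}oxy)dimethylsilane, via lithium dienolate 18 (not isolated), via dienyl phosphate 19 (not isolated), via lithium acetylide 20 (not isolated)
Conditions: LiN(i-Pr)2 (1.1 equiv), THF, −78 °C; ClP(O)(OEt)2, −78 °C → rt; then LiN(i-Pr)2 (2.3 equiv), −78 °C → rt; aq. NH4Cl
Reagents that add atoms: none
Why: Enol phosphate route from a methyl ketone to a terminal alkyne (kinetic deprotonation at the methyl group, O-phosphorylation, amide-induced elimination of diethyl phosphate), a sequence known for β-ionone itself.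

Step 9
Reactants: 21 ring A enyne
Product: 23 tert-butyl({(1R)-4-[(1E,3E)-4-iodo-3-methylbuta-1,3-dien-1-yl]-3,5,5-trimethylcyclohex-3-en-1-yl}oxy)dimethylsilane, via alkenylalane 22 (not isolated)
Conditions: Me3Al (2.5 equiv), Cp2ZrCl2 (0.5 equiv), CH2Cl2, rt; then I2, THF, −30 → 0 °C
Reagents that add atoms: trimethylaluminium, C[Al](C)C; iodine, II
Why: Zirconium-catalysed Negishi carboalumination adds methyl and aluminium syn across the terminal alkyne with methyl at the internal carbon C9, and iodinolysis of the carbon–aluminium bond with retention gives the 9E iodide.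

Step 10
Reactants: 23 silylated ring A dienyl iodide
Product: 24 (1R)-4-[(1E,3E)-4-iodo-3-methylbuta-1,3-dien-1-yl]-3,5,5-trimethylcyclohex-3-en-1-ol
Conditions: Bu4NF, THF, 0 °C → rt, dark
Reagents that add atoms: none
Why: Fluoride cleaves the silicon–oxygen bond (standard desilylation) without touching the alkenyl iodide.

Step 11
Reactants: 24 ring A hydroxy iodide; 25 α-linolenic acid
Product: 26 (1R)-4-[(1E,3E)-4-iodo-3-methylbuta-1,3-dien-1-yl]-3,5,5-trimethylcyclohex-3-en-1-yl (9Z,12Z,15Z)-octadeca-9,12,15-trienoate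
Conditions: 25 (1.3 equiv), EDC·HCl, DMAP, CH2Cl2, 0 °C → rt, dark
Reagents that add atoms: none
Why: Steglich esterification through the O-acylisourea and the acylpyridinium ion acylates the secondary alcohol under neutral conditions that leave the skipped Z-triene and the alkenyl iodide alone.

Step 12
Reactants: 27 (R)-α-ionone
Product: 31 (6R)-6-[(1E)-but-1-en-3-yn-1-yl]-1,5,5-trimethylcyclohex-1-ene, via lithium dienolate 28 (not isolated), via dienyl phosphate 29 (not isolated), via lithium acetylide 30 (not isolated)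
Conditions: LiN(i-Pr)2 (1.1 equiv), THF, −78 °C; ClP(O)(OEt)2, −78 °C → rt; then LiN(i-Pr)2 (2.3 equiv), −78 °C → rt; aq. NH4Cl
Reagents that add atoms: none
Why: The same enol phosphate route as in step 8, in which kinetic deprotonation takes the methyl group and not the hindered tertiary C6'–H, so the purchased C6' centre is kept.

Step 13
Reactants: 31 ring B enyne
Product: 32 (4R)-4-[(1E)-but-1-en-3-yn-1-yl]-3,5,5-trimethylcyclohex-2-en-1-one
Conditions: Rh2(cap)4 (dirhodium tetracaprolactamate, 1 mol %), t-BuOOH (70% aq., 6 equiv), ClCH2CH2Cl, 40 °C, no base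
Reagents that add atoms: tert-butyl hydroperoxide, CC(C)(C)OO
Why: Radical allylic oxidation by tert-butylperoxyl radicals should take the unhindered C3' methylene, as it does in α-ionone and its side-chain derivatives, because the doubly allylic C6'–H is tertiary and shielded by the C1' gem-dimethyl group and the C5' methyl, and the absence of base protects C6'.

Step 14
Reactants: 32 ring B enone
Product: 33 (1R,4R)-4-[(1E)-but-1-en-3-yn-1-yl]-3,5,5-trimethylcyclohex-2-en-1-ol
Conditions: KBH(s-Bu)3 (1.2 equiv), THF, −78 °C; aq. NH4Cl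
Reagents that add atoms: none
Why: 1,2-Reduction of the β,β-disubstituted enone by the bulky borohydride, in which the side chain sits pseudoaxial and the axial C1' methyl blocks the opposite face, so hydride should enter syn to the side chain and give the 3',6'-trans alcohol, that is 3'R from 6'R (substrate control).

Step 15
Reactants: 33 ring B hydroxy enyne
Product: 35 (1R,4R)-4-[(1E,3E)-4-iodo-3-methylbuta-1,3-dien-1-yl]-3,5,5-trimethylcyclohex-2-en-1-ol, via bis-aluminated alkenylalane 34 (not isolated)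
Conditions: Me3Al (3.5 equiv), Cp2ZrCl2 (0.5 equiv), CH2Cl2, 0 °C → rt; then I2, THF, −30 → 0 °C; Rochelle salt work-up
Reagents that add atoms: trimethylaluminium, C[Al](C)C; iodine, II
Why: Negishi carboalumination as in step 9, with the hydroxyl carried as its dimethylaluminium alkoxide at the cost of one more equivalent of Me3Al, followed by iodinolysis with retention to the 9'E iodide.

Step 16
Reactants: 35 ring B hydroxy iodide; 25 α-linolenic acid
Product: 36 (1R,4R)-4-[(1E,3E)-4-iodo-3-methylbuta-1,3-dien-1-yl]-3,5,5-trimethylcyclohex-2-en-1-yl (9Z,12Z,15Z)-octadeca-9,12,15-trienoate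
Conditions: 25 (1.3 equiv), EDC·HCl, DMAP, CH2Cl2, 0 °C → rt, dark
Reagents that add atoms: none
Why: Steglich esterification, whose neutral carbodiimide and DMAP conditions avoid ionisation of the allylic C3'–O bond, so the 3'R configuration is kept.

Step 17
Reactants: 26 ring A dienyl iodide linolenate; 10 stannyl–boryl pentaene linchpin; 36 ring B dienyl iodide linolenate
Product: 38 (3R,3'R,6'R)-β,ε-carotene-3,3'-diyl bis[(9Z,12Z,15Z)-octadeca-9,12,15-trienoate], via heptaenyl boronate 37 (not isolated)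
Conditions: 26 (1.00 equiv), 10 (1.00 equiv), Pd2(dba)3 (5 mol %), AsPh3 (40 mol %), degassed DMF/THF, rt, dark; then 36 (1.1 equiv), degassed 3 M aq. K3PO4 (3 equiv), rt → 35 °C; chromatography on deactivated silica under argon in dim light
Reagents that add atoms: none
Why: Zerovalent palladium inserts into the C10–I bond of 26, the alkenyl–tin end of 10 transmetalates without base and reductive elimination forms C10–C11 to give 37, and once 36 and aqueous K3PO4 are added a second cycle (insertion into C10'–I, base-assisted boron-to-palladium transmetalation, reductive elimination) forms C10'–C11'. The closest known reaction type is the one-pot Stille then Suzuki–Miyaura coupling of stannyl–boryl diene and polyene linchpins with two different alkenyl halides. No ring is closed and no stereocentre is created; C3, C3', C6' and every alkene geometry come in with 26, 10 and 36, and both couplings proceed with retention at the sp2 carbons. The selectivity needed is between the two linchpin termini, and the two different metals secure it: the pinacol boronate does not transmetalate until base is present, whereas the stannane does, so 26 meets only C11 and 36 only C11'. A strict 1:1 ratio of 26 to 10, with consumption of both checked before 36 is added, keeps the symmetric ring A/ring A and ring B/ring B diesters out. The weakly bound arsine allows the tin step at room temperature, the allylic 3'-ester of 36 meets palladium only in the second stage, where insertion into the C–I bond should outrun ionisation of the allylic carboxylate, and the phosphate base is too mild to cleave the esters or move the skipped Z-alkenes.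

Compound list
1 | (2E,4E,6E)-2,7-dimethylocta-2,4,6-trienedial | O=C/C(C)=C/C=C/C=C(C)/C=O | starting material
2 | 2-(dichloromethyl)-4,4,5,5-tetramethyl-1,3,2-dioxaborolane | ClC(Cl)B1OC(C)(C)C(C)(C)O1 | starting material
3 | 2-(diiodomethyl)-4,4,5,5-tetramethyl-1,3,2-dioxaborolane (formed by halide exchange, not isolated) | IC(I)B1OC(C)(C)C(C)(C)O1 | intermediate
4 | (2E,4E,6E,8E)-2,7-dimethyl-9-(4,4,5,5-tetramethyl-1,3,2-dioxaborolan-2-yl)nona-2,4,6,8-tetraenal | O=C/C(C)=C/C=C/C=C(C)/C=C/B1OC(C)(C)C(C)(C)O1 | intermediate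
5 | dibromomethane | BrCBr | starting material
6 | tributyltin chloride | CCCC[Sn](Cl)(CCCC)CCCC | starting material
7 | dibromomethyllithium (not isolated) | [Li]C(Br)Br | intermediate
8 | tributyl(dibromomethyl)stannane | CCCC[Sn](CCCC)(CCCC)C(Br)Br | intermediate
9 | tributyl(diiodomethyl)stannane (formed by halide exchange, not isolated) | CCCC[Sn](CCCC)(CCCC)C(I)I | intermediate
10 | tributyl[(1E,3E,5E,7E,9E)-3,8-dimethyl-10-(4,4,5,5-tetramethyl-1,3,2-dioxaborolan-2-yl)deca-1,3,5,7,9-pentaen-1-yl]stannane | CCCC[Sn](CCCC)(CCCC)/C=C/C(C)=C/C=C/C=C(C)/C=C/B1OC(C)(C)C(C)(C)O1 | intermediate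
11 | ketoisophorone (2,6,6-trimethylcyclohex-2-ene-1,4-dione) | CC1=CC(=O)CC(C)(C)C1=O | starting material
12 | (4S)-4-hydroxy-2,6,6-trimethylcyclohex-2-en-1-one | O[C@@H]1C=C(C)C(=O)C(C)(C)C1 | intermediate
13 | (4S)-4-{[tert-butyl(dimethyl)silyl]oxy}-2,6,6-trimethylcyclohex-2-en-1-one | CC(C)(C)[Si](C)(C)O[C@@H]1C=C(C)C(=O)C(C)(C)C1 | intermediate
14 | lithium (4R)-4-{[tert-butyl(dimethyl)silyl]oxy}-2,6,6-trimethylcyclohex-1-en-1-olate (not isolated) | CC(C)(C)[Si](C)(C)O[C@@H]1CC(C)=C(O[Li])C(C)(C)C1 | intermediate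
15 | (4R)-4-{[tert-butyl(dimethyl)silyl]oxy}-2,6,6-trimethylcyclohex-1-en-1-yl trifluoromethanesulfonate | CC(C)(C)[Si](C)(C)O[C@@H]1CC(C)=C(OS(=O)(=O)C(F)(F)F)C(C)(C)C1 | intermediate
16 | methyl vinyl ketone (but-3-en-2-one) | CC(=O)C=C | starting material
17 | (3E)-4-[(4R)-4-{[tert-butyl(dimethyl)silyl]oxy}-2,6,6-trimethylcyclohex-1-en-1-yl]but-3-en-2-one | CC(C)(C)[Si](C)(C)O[C@@H]1CC(C)=C(/C=C/C(C)=O)C(C)(C)C1 | intermediate
18 | lithium dienolate of 17, deprotonated at the methyl group (not isolated) | CC(C)(C)[Si](C)(C)O[C@@H]1CC(C)=C(/C=C/C(=C)O[Li])C(C)(C)C1 | intermediate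
19 | diethyl (3E)-4-[(4R)-4-{[tert-butyl(dimethyl)silyl]oxy}-2,6,6-trimethylcyclohex-1-en-1-yl]buta-1,3-dien-2-yl phosphate (not isolated) | CC(C)(C)[Si](C)(C)O[C@@H]1CC(C)=C(/C=C/C(=C)OP(=O)(OCC)OCC)C(C)(C)C1 | intermediate
20 | lithium acetylide of 21 (not isolated) | CC(C)(C)[Si](C)(C)O[C@@H]1CC(C)=C(/C=C/C#C[Li])C(C)(C)C1 | intermediate
21 | tert-butyl({(1R)-4-[(1E)-but-1-en-3-yn-1-yl]-3,5,5-trimethylcyclohex-3-en-1-yl}oxy)dimethylsilane | CC(C)(C)[Si](C)(C)O[C@@H]1CC(C)=C(/C=C/C#C)C(C)(C)C1 | intermediate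
22 | dimethyl[(1E,3E)-2-methyl-4-(ring A)buta-1,3-dien-1-yl]alane, ring A as in 21 (not isolated) | CC(C)(C)[Si](C)(C)O[C@@H]1CC(C)=C(/C=C/C(C)=C/[Al](C)C)C(C)(C)C1 | intermediate
23 | tert-butyl({(1R)-4-[(1E,3E)-4-iodo-3-methylbuta-1,3-dien-1-yl]-3,5,5-trimethylcyclohex-3-en-1-yl}oxy)dimethylsilane | CC(C)(C)[Si](C)(C)O[C@@H]1CC(C)=C(/C=C/C(C)=C/I)C(C)(C)C1 | intermediate
24 | (1R)-4-[(1E,3E)-4-iodo-3-methylbuta-1,3-dien-1-yl]-3,5,5-trimethylcyclohex-3-en-1-ol | O[C@@H]1CC(C)=C(/C=C/C(C)=C/I)C(C)(C)C1 | intermediate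
25 | α-linolenic acid, (9Z,12Z,15Z)-octadeca-9,12,15-trienoic acid | CC/C=C\C/C=C\C/C=C\CCCCCCCC(=O)O | starting material
26 | (1R)-4-[(1E,3E)-4-iodo-3-methylbuta-1,3-dien-1-yl]-3,5,5-trimethylcyclohex-3-en-1-yl (9Z,12Z,15Z)-octadeca-9,12,15-trienoate | CC/C=C\C/C=C\C/C=C\CCCCCCCC(=O)O[C@@H]1CC(C)=C(/C=C/C(C)=C/I)C(C)(C)C1 | intermediate
27 | (R)-α-ionone, (3E)-4-[(1R)-2,6,6-trimethylcyclohex-2-en-1-yl]but-3-en-2-one | CC(=O)/C=C/[C@H]1C(C)=CCCC1(C)C | starting material
28 | lithium dienolate of 27, deprotonated at the methyl group (not isolated) | [Li]OC(=C)/C=C/[C@H]1C(C)=CCCC1(C)C | intermediate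
29 | diethyl (3E)-4-[(1R)-2,6,6-trimethylcyclohex-2-en-1-yl]buta-1,3-dien-2-yl phosphate (not isolated) | C=C(OP(=O)(OCC)OCC)/C=C/[C@H]1C(C)=CCCC1(C)C | intermediate
30 | lithium acetylide of 31 (not isolated) | [Li]C#C/C=C/[C@H]1C(C)=CCCC1(C)C | intermediate
31 | (6R)-6-[(1E)-but-1-en-3-yn-1-yl]-1,5,5-trimethylcyclohex-1-ene | C#C/C=C/[C@H]1C(C)=CCCC1(C)C | intermediate
32 | (4R)-4-[(1E)-but-1-en-3-yn-1-yl]-3,5,5-trimethylcyclohex-2-en-1-one | C#C/C=C/[C@H]1C(C)=CC(=O)CC1(C)C | intermediate
33 | (1R,4R)-4-[(1E)-but-1-en-3-yn-1-yl]-3,5,5-trimethylcyclohex-2-en-1-ol | C#C/C=C/[C@H]1C(C)=C[C@H](O)CC1(C)C | intermediate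
34 | alkenyl(dimethyl)alane of 33 with the hydroxyl as its dimethylaluminium alkoxide (not isolated) | C[Al](C)/C=C(C)/C=C/[C@H]1C(C)=C[C@H](O[Al](C)C)CC1(C)C | intermediate
35 | (1R,4R)-4-[(1E,3E)-4-iodo-3-methylbuta-1,3-dien-1-yl]-3,5,5-trimethylcyclohex-2-en-1-ol | I/C=C(C)/C=C/[C@H]1C(C)=C[C@H](O)CC1(C)C | intermediate
36 | (1R,4R)-4-[(1E,3E)-4-iodo-3-methylbuta-1,3-dien-1-yl]-3,5,5-trimethylcyclohex-2-en-1-yl (9Z,12Z,15Z)-octadeca-9,12,15-trienoate | I/C=C(C)/C=C/[C@H]1C(C)=C[C@H](OC(=O)CCCCCCC/C=C\C/C=C\C/C=C\CC)CC1(C)C | intermediate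
37 | ring A linolenate carrying the all-E C7–C11' heptaenyl chain that ends in the pinacol boronate at C11' (not isolated) | CC/C=C\C/C=C\C/C=C\CCCCCCCC(=O)O[C@@H]1CC(C)=C(/C=C/C(C)=C/C=C/C(C)=C/C=C/C=C(C)/C=C/B2OC(C)(C)C(C)(C)O2)C(C)(C)C1 | intermediate
38 | (3R,3'R,6'R)-β,ε-carotene-3,3'-diyl bis[(9Z,12Z,15Z)-octadeca-9,12,15-trienoate] (lutein di-α-linolenate, CNP0400996.1) | CC/C=C\C/C=C\C/C=C\CCCCCCCC(=O)O[C@@H]1CC(C)=C(/C=C/C(C)=C/C=C/C(C)=C/C=C/C=C(C)/C=C/C=C(C)/C=C/[C@H]2C(C)=C[C@H](OC(=O)CCCCCCC/C=C\C/C=C\C/C=C\CC)CC2(C)C)C(C)(C)C1 | target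

Total step count: 17 (linchpin 3, ring A iodide 8, ring B iodide 5, coupling 1).
Longest linear sequence: 9 steps (11 → 12 → 13 → 15 → 17 → 21 → 23 → 24 → 26 → 38, steps 4 to 11 and step 17).

Steps most likely to fail

Step 17. The two ring iodides may be scrambled over the two linchpin ends if the tin coupling is incomplete when base is added, giving isomeric symmetric diesters that are hard to remove, and zerovalent palladium may ionise the allylic 3'-ester. The fallback makes the same two bonds on the free alcohols and acylates last. It sets out from 24, 10 and 35: base-free Stille coupling of 24 with 10 gives the ring A hydroxy heptaenyl pinacol boronate F1, which is isolated; Suzuki–Miyaura coupling of F1 with 35 (aq. K3PO4) gives (3R,3'R,6'R)-lutein F2, which is freed from isomeric carotenoids by crystallisation; double Steglich acylation of F2 with 25 returns to the route at 38.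

Step 13. Hydrogen abstraction may occur at the doubly allylic C6'–H, or peroxyl radicals may add to the enyne, instead of oxidation at C3'. The fallback carries out the oxidation on a ketal, a substrate class on which C3' oxidation is known, and builds the alkyne afterwards. It sets out from 27: ketalisation with ethylene glycol (HC(OEt)3, cat. p-TsOH, rt) gives (R)-α-ionone ethylene ketal F3; allylic oxidation with t-BuOOH gives 3-oxo-α-ionone ethylene ketal F4; KBH(s-Bu)3 gives the 3,6-trans hydroxy ketal F5; dilute HCl in THF gives (3R,6R)-3-hydroxy-α-ionone F6; TBSCl and imidazole give the silyl ether F7; LiN(i-Pr)2 gives the lithium dienolate F8, ClP(O)(OEt)2 the dienyl phosphate F9, more LiN(i-Pr)2 the lithium acetylide F10 and work-up the silylated enyne F11; Bu4NF returns to the route at 33.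

Step 7. Insertion of methyl vinyl ketone into the hindered tetrasubstituted alkenylpalladium may be slow, so that reduction of the triflate and oligomerisation of the enone take over. The fallback builds the enone by carbonyl chemistry. It sets out from 15: palladium-catalysed formylation (Pd(PPh3)4, CO, Bu3SnH, LiCl, THF, 50 °C) gives (4R)-4-{[tert-butyl(dimethyl)silyl]oxy}-2,6,6-trimethylcyclohex-1-ene-1-carbaldehyde F12, and aldol condensation of F12 with acetone (NaOEt, acetone, rt) returns to the route at 17.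

Further compounds
F1 | step 17 | (1R)-ring A alcohol carrying the all-E C7–C11' heptaenyl chain that ends in the pinacol boronate | O[C@@H]1CC(C)=C(/C=C/C(C)=C/C=C/C(C)=C/C=C/C=C(C)/C=C/B2OC(C)(C)C(C)(C)O2)C(C)(C)C1
F2 | step 17 | (3R,3'R,6'R)-lutein | O[C@@H]1CC(C)=C(/C=C/C(C)=C/C=C/C(C)=C/C=C/C=C(C)/C=C/C=C(C)/C=C/[C@H]2C(C)=C[C@H](O)CC2(C)C)C(C)(C)C1
F3 | step 13 | 2-methyl-2-{(E)-2-[(1R)-2,6,6-trimethylcyclohex-2-en-1-yl]ethenyl}-1,3-dioxolane | CC1(/C=C/[C@H]2C(C)=CCCC2(C)C)OCCO1
F4 | step 13 | (4R)-3,5,5-trimethyl-4-[(E)-2-(2-methyl-1,3-dioxolan-2-yl)ethenyl]cyclohex-2-en-1-one | CC1(/C=C/[C@H]2C(C)=CC(=O)CC2(C)C)OCCO1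
F5 | step 13 | (1R,4R)-3,5,5-trimethyl-4-[(E)-2-(2-methyl-1,3-dioxolan-2-yl)ethenyl]cyclohex-2-en-1-ol | CC1(/C=C/[C@H]2C(C)=C[C@H](O)CC2(C)C)OCCO1
F6 | step 13 | (3R,6R)-3-hydroxy-α-ionone | CC(=O)/C=C/[C@H]1C(C)=C[C@H](O)CC1(C)C
F7 | step 13 | (3R,6R)-3-{[tert-butyl(dimethyl)silyl]oxy}-α-ionone | CC(=O)/C=C/[C@H]1C(C)=C[C@H](O[Si](C)(C)C(C)(C)C)CC1(C)C
F8 | step 13 | lithium dienolate of F7 | [Li]OC(=C)/C=C/[C@H]1C(C)=C[C@H](O[Si](C)(C)C(C)(C)C)CC1(C)C
F9 | step 13 | diethyl dienyl phosphate of F7 | C=C(OP(=O)(OCC)OCC)/C=C/[C@H]1C(C)=C[C@H](O[Si](C)(C)C(C)(C)C)CC1(C)C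
F10 | step 13 | lithium acetylide of F11 | [Li]C#C/C=C/[C@H]1C(C)=C[C@H](O[Si](C)(C)C(C)(C)C)CC1(C)C
F11 | step 13 | tert-butyl({(1R,4R)-4-[(1E)-but-1-en-3-yn-1-yl]-3,5,5-trimethylcyclohex-2-en-1-yl}oxy)dimethylsilane | C#C/C=C/[C@H]1C(C)=C[C@H](O[Si](C)(C)C(C)(C)C)CC1(C)C
F12 | step 7 | (4R)-4-{[tert-butyl(dimethyl)silyl]oxy}-2,6,6-trimethylcyclohex-1-ene-1-carbaldehyde | CC(C)(C)[Si](C)(C)O[C@@H]1CC(C)=C(C=O)C(C)(C)C1
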